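**Strategy.** Everything rests on building ring A of the 4′-methoxyflavone unit de novo around C8, the carbon that carries the diaryl ether oxygen between C7–O and C8a–O1. Opened up, C8 is just the α-carbon of an aryloxyacetic acid, so the crowded C8–O–aryl bond is made by simple O-alkylation. The key step is a thermal benzannulation of a 4-aryloxy-3-benzyloxycyclobutenone (from the aryloxyketene and benzyl ethynyl ether) with ethoxyacetylene. In one operation it closes the benzene ring with oxygen on C5, C7, C8 and C8a and only the C8a hydroxyl free. Both pyrone rings are then added by diketone cyclodehydration, the apigenin unit on the benzoate handle.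

Key step: step 5

Remark: locants C4a, C5–C8 and C8a refer to ring A of the 4′-methoxyflavone unit; the target has no stereocentre and every transient stereocentre of the route is racemic.

**Step 1**
Reactants: 1 methyl 4-hydroxybenzoate; 2 tert-butyl bromoacetate
Product: 3 tert-butyl 2-[4-(methoxycarbonyl)phenoxy]acetate
Conditions: K2CO3, acetone, reflux
Reagents that add atoms: none
Why: Williamson O-alkylation of the acidic phenol by the primary α-bromo ester should proceed cleanly under carbonate without touching either ester.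

**Step 2**
Reactants: 3 tert-butyl 2-[4-(methoxycarbonyl)phenoxy]acetate
Product: 5 2-[4-(methoxycarbonyl)phenoxy]acetyl chloride, via carboxylic acid 4 (not isolated)
Conditions: SOCl2 (excess), cat. HCl, rt; volatiles removed in vacuo
Reagents that add atoms: thionyl chloride, ClS(Cl)=O
Why: HCl-promoted alkyl–oxygen cleavage of the tert-butyl ester followed by chlorination of the liberated acid is a known direct tert-butyl ester to acid chloride conversion, under which a methyl benzoate is inert.

**Step 3**
Reactants: 6 benzyl alcohol; 7 trichloroethylene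
Product: 10 benzyl ethynyl ether, via dichlorovinyl ether 8 (not isolated), via lithium acetylide 9 (not isolated)
Conditions: KH, THF, 0 °C; 7, −50 °C → rt; then n-BuLi (2.3 equiv), −78 → −40 °C; H2O, −78 °C; cold pentane extraction, solution used at once
Reagents that add atoms: none
Why: Addition–elimination of the alkoxide on trichloroethylene followed by n-BuLi elimination and chlorine–lithium exchange is the standard one-flask entry to terminal ynol ethers, and cold protonation with immediate use should avoid the (3,3)-sigmatropic decay open to benzylic alkynyl ethers.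

**Step 4**
Reactants: 5 2-[4-(methoxycarbonyl)phenoxy]acetyl chloride; 10 benzyl ethynyl ether
Product: 12 methyl 4-{[2-(benzyloxy)-4-oxocyclobut-2-en-1-yl]oxy}benzoate (racemic), via aryloxyketene 11 (not isolated)
Conditions: Et3N (1.3 equiv), 10 (2 equiv), CH2Cl2, 0 °C → rt, 5 added slowly; quick filtration through Et3N-deactivated silica
Reagents that add atoms: none
Why: The ketene–alkoxyacetylene (2+2) cycloaddition should give the 3-alkoxycyclobutenone because the unsubstituted alkyne carbon attacks the carbonyl carbon of the ketene, which is kept at low concentration by slow dehydrochlorination; the C4 stereocentre forms racemic and is erased in step 5.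

**Step 5**
Reactants: 12 methyl 4-{[2-(benzyloxy)-4-oxocyclobut-2-en-1-yl]oxy}benzoate; 13 ethoxyacetylene
Product: 18 methyl 4-[2-(benzyloxy)-4-ethoxy-6-hydroxyphenoxy]benzoate, via vinylketene 14 (not isolated), via vinylcyclobutenone 15 (not isolated), via dienylketene 16 (not isolated), via cyclohexadienone 17 (not isolated)
Conditions: 13 (3 equiv, hexane solution), toluene, 80 °C, sealed tube
Reagents that add atoms: none
Why: Heating should open 12 by 4π-electrocyclic cleavage of the C(=O)–CH(OAr) bond (the future C8a–C8 bond) to vinylketene 14 with the aryloxy group on the diene terminus; the unsubstituted carbon of ethoxyacetylene then attacks the ketene carbonyl carbon in a (2+2) cycloaddition that makes C8a–C4a and C5–C6, and adduct 15 reopens to dienylketene 16. Ring A is closed by thermal disrotatory 6π-electrocyclisation of 16, which re-forms C8–C8a, and dienone 17, having a hydrogen on C8, aromatises by enolisation. The closest known reaction is the Danheiser benzannulation of cyclobutenones with alkoxyacetylenes; the 3-alkoxy-4-aryloxy pattern is an untried substrate for it, not a new reaction type. No stereocentre is created in the product, and the racemic centres of 12, 15 and 17 all end as aromatic carbons. The step needs only the regiochemistry of alkyne addition (OEt on C5, H on C4a), which the polarisation of the ynol ether towards the electrophilic ketene carbon secures, while reversible ring opening funnels material through the one dienylketene geometry able to cyclise. The neutral thermal conditions should leave the ester, the benzyl ether and the diaryl ether untouched and deliver the C8a hydroxyl as the only free phenol.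

**Step 6**
Reactants: 18 methyl 4-[2-(benzyloxy)-4-ethoxy-6-hydroxyphenoxy]benzoate
Product: 19 methyl 4-(4-ethoxy-2,6-dihydroxyphenoxy)benzoate
Conditions: H2 (1 atm), Pd/C, EtOAc, rt
Reagents that add atoms: none
Why: Hydrogenolysis of the aryl benzyl ether spares the ester, the ethyl ether and the diaryl ether, and it gives a ring with a mirror plane through C8 and C5, so that C4a and C6 become equivalent for the acylation that follows.

**Step 7**
Reactants: 19 methyl 4-(4-ethoxy-2,6-dihydroxyphenoxy)benzoate
Product: 20 methyl 4-(3-acetyl-4-ethoxy-2,6-dihydroxyphenoxy)benzoate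
Conditions: Ac2O (1.1 equiv), BF3·OEt2, rt → 50 °C; then H2O
Reagents that add atoms: acetic anhydride, CC(=O)OC(C)=O
Why: BF3-mediated Friedel–Crafts/Fries C-acetylation of this phloroglucinol-type ring can give only one monoketone because the two free positions are equivalent, and chelation of the product ketone should prevent a second acylation; no acid-labile benzyl ether is present at this stage.

**Step 8**
Reactants: 20 methyl 4-(3-acetyl-4-ethoxy-2,6-dihydroxyphenoxy)benzoate; 21 benzyl bromide
Product: 22 methyl 4-[3-acetyl-6-(benzyloxy)-4-ethoxy-2-hydroxyphenoxy]benzoate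
Conditions: 21 (1.05 equiv), K2CO3, acetone, 50 °C
Reagents that add atoms: none
Why: Williamson benzylation should take only the free, more acidic hydroxyl para to the acetyl group, as with 2,4-dihydroxyacetophenones, leaving the hydrogen-bonded C8a hydroxyl next to the aryloxy carbon as the one that later closes the pyrone.

**Step 9**
Reactants: 22 methyl 4-[3-acetyl-6-(benzyloxy)-4-ethoxy-2-hydroxyphenoxy]benzoate; 23 4-methoxybenzoyl chloride
Product: 24 methyl 4-{6-(benzyloxy)-4-ethoxy-2-hydroxy-3-[3-(4-methoxyphenyl)-3-oxopropanoyl]phenoxy}benzoate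
Conditions: LiN(SiMe3)2 (3.2 equiv), THF, −78 °C; 23, −78 °C → rt; aq. HCl
Reagents that add atoms: none
Why: The phenoxide–enolate dianion should be C-aroylated by the acid chloride at low temperature (one-flask Baker–Venkataraman-type diketone synthesis), where the remote methyl benzoate does not react.

**Step 10**
Reactants: 24 methyl 4-{6-(benzyloxy)-4-ethoxy-2-hydroxy-3-[3-(4-methoxyphenyl)-3-oxopropanoyl]phenoxy}benzoate
Product: 25 methyl 4-{[7-(benzyloxy)-5-ethoxy-2-(4-methoxyphenyl)-4-oxo-4H-chromen-8-yl]oxy}benzoate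
Conditions: TsOH·H2O (cat.), toluene, 90 °C
Reagents that add atoms: none
Why: Acid-catalysed cyclodehydration of the 2-hydroxyaryl 1,3-diketone can use only the free C8a hydroxyl, because O5 is ethylated, so the 8-aryloxy and not the 6-aryloxy flavone should form.

**Step 11**
Reactants: 26 2,4,6-trihydroxyacetophenone; 21 benzyl bromide
Product: 27 1-[2,4-bis(benzyloxy)-6-hydroxyphenyl]ethanone
Conditions: 21 (2.1 equiv), K2CO3, DMF, rt
Reagents that add atoms: none
Why: Williamson benzylation with two equivalents stops at the bis-ether because the last ortho hydroxyl is held in a hydrogen bond to the ketone, the known selective protection of this acetophenone.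

**Step 12**
Reactants: 25 methyl 4-{[7-(benzyloxy)-5-ethoxy-2-(4-methoxyphenyl)-4-oxo-4H-chromen-8-yl]oxy}benzoate
Product: 28 4-{[7-(benzyloxy)-5-ethoxy-2-(4-methoxyphenyl)-4-oxo-4H-chromen-8-yl]oxy}benzoic acid
Conditions: LiOH·H2O, THF/H2O, rt → 40 °C; then aq. HCl
Reagents that add atoms: lithium hydroxide, [Li+].[OH-]
Why: Mild saponification of the methyl benzoate should leave the electron-rich 5,7-dialkoxyflavone intact, since opening of the pyrone needs hot concentrated alkali.

**Step 13**
Reactants: 28 4-{[7-(benzyloxy)-5-ethoxy-2-(4-methoxyphenyl)-4-oxo-4H-chromen-8-yl]oxy}benzoic acid; 27 1-[2,4-bis(benzyloxy)-6-hydroxyphenyl]ethanone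
Product: 30 1-[2,4-bis(benzyloxy)-6-hydroxyphenyl]-3-(4-{[7-(benzyloxy)-5-ethoxy-2-(4-methoxyphenyl)-4-oxo-4H-chromen-8-yl]oxy}phenyl)propane-1,3-dione, via acid chloride 29 (not isolated)
Conditions: 28, 1-chloro-N,N,2-trimethylprop-1-en-1-amine, CH2Cl2, 0 °C → rt; then added to 27 and LiN(SiMe3)2 (3.1 equiv), THF, −78 → 0 °C; aq. HCl
Reagents that add atoms: none
Why: The α-chloroenamine makes the acid chloride under neutral conditions that cannot activate the pyrone carbonyl, and the dianion of 27 should then be C-aroylated as in step 9 (Baker–Venkataraman-type).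

**Step 14**
Reactants: 30 1-[2,4-bis(benzyloxy)-6-hydroxyphenyl]-3-(4-{[7-(benzyloxy)-5-ethoxy-2-(4-methoxyphenyl)-4-oxo-4H-chromen-8-yl]oxy}phenyl)propane-1,3-dione
Product: 31 7-(benzyloxy)-8-{4-[5,7-bis(benzyloxy)-4-oxo-4H-chromen-2-yl]phenoxy}-5-ethoxy-2-(4-methoxyphenyl)-4H-chromen-4-one
Conditions: TsOH·H2O (cat.), toluene, 90 °C
Reagents that add atoms: none
Why: Acid-catalysed cyclodehydration of the second 2-hydroxyaryl 1,3-diketone should close the pyrone of the apigenin unit under conditions that aryl benzyl ethers tolerate.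

**Step 15**
Reactants: 31 7-(benzyloxy)-8-{4-[5,7-bis(benzyloxy)-4-oxo-4H-chromen-2-yl]phenoxy}-5-ethoxy-2-(4-methoxyphenyl)-4H-chromen-4-one
Product: 32 8-[4-(5,7-dihydroxy-4-oxo-4H-chromen-2-yl)phenoxy]-5,7-dihydroxy-2-(4-methoxyphenyl)-4H-chromen-4-one (CNP0295851.0)
Conditions: BCl3 (excess), C6HMe5, CH2Cl2, −78 °C → rt; MeOH/H2O quench
Reagents that add atoms: none
Why: Lewis-acid dealkylation with BCl3 should remove the three benzyl ethers at low temperature (pentamethylbenzene traps the benzyl cations) and, on warming, the ethyl ether on O5 through chelation to the C4 carbonyl, while the unchelated 4′-methyl ether is spared and the mild temperature should give no Wessely–Moser isomerisation.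

**Compound list**
1 | methyl 4-hydroxybenzoate | COC(=O)c1ccc(O)cc1 | starting material
2 | tert-butyl bromoacetate | CC(C)(C)OC(=O)CBr | starting material
3 | tert-butyl 2-[4-(methoxycarbonyl)phenoxy]acetate | COC(=O)c1ccc(OCC(=O)OC(C)(C)C)cc1 | intermediate
4 | 2-[4-(methoxycarbonyl)phenoxy]acetic acid | COC(=O)c1ccc(OCC(=O)O)cc1 | intermediate
5 | 2-[4-(methoxycarbonyl)phenoxy]acetyl chloride | COC(=O)c1ccc(OCC(=O)Cl)cc1 | intermediate
6 | benzyl alcohol | OCc1ccccc1 | starting material
7 | trichloroethylene | ClC=C(Cl)Cl | starting material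
8 | benzyl (E)-1,2-dichlorovinyl ether | Cl/C=C(/Cl)OCc1ccccc1 | intermediate
9 | lithium 2-(benzyloxy)ethynide | [Li]C#COCc1ccccc1 | intermediate
10 | benzyl ethynyl ether | C#COCc1ccccc1 | intermediate
11 | methyl 4-[(2-oxoethenyl)oxy]benzoate (the aryloxyketene) | COC(=O)c1ccc(OC=C=O)cc1 | intermediate
12 | methyl 4-{[2-(benzyloxy)-4-oxocyclobut-2-en-1-yl]oxy}benzoate (racemic) | O=C1C=C(OCc2ccccc2)C1Oc1ccc(C(=O)OC)cc1 | intermediate
13 | ethoxyacetylene | C#COCC | starting material
14 | methyl 4-{[(1Z)-2-(benzyloxy)-4-oxobuta-1,3-dien-1-yl]oxy}benzoate (aryloxy group trans to the ketene carbon) | O=C=C/C(OCc1ccccc1)=C/Oc1ccc(C(=O)OC)cc1 | intermediate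
15 | methyl 4-{[(Z)-2-(benzyloxy)-2-(2-ethoxy-4-oxocyclobut-2-en-1-yl)ethenyl]oxy}benzoate (racemic) | O=C1C=C(OCC)C1/C(OCc1ccccc1)=C/Oc1ccc(C(=O)OC)cc1 | intermediate
16 | methyl 4-{[(1Z,3E)-2-(benzyloxy)-4-ethoxy-6-oxohexa-1,3,5-trien-1-yl]oxy}benzoate | O=C=C/C(OCC)=C\C(OCc1ccccc1)=C\Oc1ccc(C(=O)OC)cc1 | intermediate
17 | methyl 4-{[2-(benzyloxy)-4-ethoxy-6-oxocyclohexa-2,4-dien-1-yl]oxy}benzoate (racemic) | O=C1C=C(OCC)C=C(OCc2ccccc2)C1Oc1ccc(C(=O)OC)cc1 | intermediate
18 | methyl 4-[2-(benzyloxy)-4-ethoxy-6-hydroxyphenoxy]benzoate | CCOc1cc(O)c(Oc2ccc(C(=O)OC)cc2)c(OCc2ccccc2)c1 | intermediate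
19 | methyl 4-(4-ethoxy-2,6-dihydroxyphenoxy)benzoate | CCOc1cc(O)c(Oc2ccc(C(=O)OC)cc2)c(O)c1 | intermediate
20 | methyl 4-(3-acetyl-4-ethoxy-2,6-dihydroxyphenoxy)benzoate | CCOc1cc(O)c(Oc2ccc(C(=O)OC)cc2)c(O)c1C(C)=O | intermediate
21 | benzyl bromide | BrCc1ccccc1 | starting material
22 | methyl 4-[3-acetyl-6-(benzyloxy)-4-ethoxy-2-hydroxyphenoxy]benzoate | CCOc1cc(OCc2ccccc2)c(Oc2ccc(C(=O)OC)cc2)c(O)c1C(C)=O | intermediate
23 | 4-methoxybenzoyl chloride | COc1ccc(C(=O)Cl)cc1 | starting material
24 | methyl 4-{6-(benzyloxy)-4-ethoxy-2-hydroxy-3-[3-(4-methoxyphenyl)-3-oxopropanoyl]phenoxy}benzoate | CCOc1cc(OCc2ccccc2)c(Oc2ccc(C(=O)OC)cc2)c(O)c1C(=O)CC(=O)c1ccc(OC)cc1 | intermediate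
25 | methyl 4-{[7-(benzyloxy)-5-ethoxy-2-(4-methoxyphenyl)-4-oxo-4H-chromen-8-yl]oxy}benzoate | CCOc1cc(OCc2ccccc2)c(Oc2ccc(C(=O)OC)cc2)c2oc(-c3ccc(OC)cc3)cc(=O)c12 | intermediate
26 | 2,4,6-trihydroxyacetophenone | CC(=O)c1c(O)cc(O)cc1O | starting material
27 | 1-[2,4-bis(benzyloxy)-6-hydroxyphenyl]ethanone | CC(=O)c1c(O)cc(OCc2ccccc2)cc1OCc1ccccc1 | intermediate
28 | 4-{[7-(benzyloxy)-5-ethoxy-2-(4-methoxyphenyl)-4-oxo-4H-chromen-8-yl]oxy}benzoic acid | CCOc1cc(OCc2ccccc2)c(Oc2ccc(C(=O)O)cc2)c2oc(-c3ccc(OC)cc3)cc(=O)c12 | intermediate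
29 | 4-{[7-(benzyloxy)-5-ethoxy-2-(4-methoxyphenyl)-4-oxo-4H-chromen-8-yl]oxy}benzoyl chloride | CCOc1cc(OCc2ccccc2)c(Oc2ccc(C(=O)Cl)cc2)c2oc(-c3ccc(OC)cc3)cc(=O)c12 | intermediate
30 | 1-[2,4-bis(benzyloxy)-6-hydroxyphenyl]-3-(4-{[7-(benzyloxy)-5-ethoxy-2-(4-methoxyphenyl)-4-oxo-4H-chromen-8-yl]oxy}phenyl)propane-1,3-dione | CCOc1cc(OCc2ccccc2)c(Oc2ccc(C(=O)CC(=O)c3c(O)cc(OCc4ccccc4)cc3OCc3ccccc3)cc2)c2oc(-c3ccc(OC)cc3)cc(=O)c12 | intermediate
31 | 7-(benzyloxy)-8-{4-[5,7-bis(benzyloxy)-4-oxo-4H-chromen-2-yl]phenoxy}-5-ethoxy-2-(4-methoxyphenyl)-4H-chromen-4-one | CCOc1cc(OCc2ccccc2)c(Oc2ccc(-c3cc(=O)c4c(OCc5ccccc5)cc(OCc5ccccc5)cc4o3)cc2)c2oc(-c3ccc(OC)cc3)cc(=O)c12 | intermediate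
32 | 8-[4-(5,7-dihydroxy-4-oxo-4H-chromen-2-yl)phenoxy]-5,7-dihydroxy-2-(4-methoxyphenyl)-4H-chromen-4-one (CNP0295851.0, no stereocentre) | COc1ccc(-c2cc(=O)c3c(O)cc(O)c(Oc4ccc(-c5cc(=O)c6c(O)cc(O)cc6o5)cc4)c3o2)cc1 | target

**Step count.** Total: 15 steps. Longest linear sequence: 13 steps (steps 1, 2, 4 to 10, 12 to 15).

**Steps most likely to fail**

Step 5. The ring opening of the donor-stabilised cyclobutenone may be too slow at temperatures the ynol ether tolerates, or the electron-rich vinylketene may be consumed by self-condensation or by acylating the product phenol before the alkyne traps it. The fallback gives up the de novo ring and makes the diaryl ether by copper catalysis; it sets out from 1 and comes back at 19. Phloroglucinol (bought) is mono-etherified with ethanol and HCl to 5-ethoxybenzene-1,3-diol F1, which is protected with chloromethyl methyl ether and iPr2NEt as 1-ethoxy-3,5-bis(methoxymethoxy)benzene F2. Lithiation between the two acetal oxygens (n-BuLi, THF, 0 °C) and an iodine quench should give 5-ethoxy-2-iodo-1,3-bis(methoxymethoxy)benzene F3. Ullmann coupling of F3 with 1 (CuI, picolinic acid, K3PO4, DMSO, 90 °C) should give methyl 4-[4-ethoxy-2,6-bis(methoxymethoxy)phenoxy]benzoate F4, and HCl in methanol removes both acetals to reach 19.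

Step 4. Self-condensation of the monosubstituted ketene and sigmatropic or oligomeric decay of the benzylic ynol ether may outrun the cross-cycloaddition. The fallback replaces the benzylic carrier of O7 by a secondary alkyl one, which has no sigmatropic path, can be distilled and can be used in large excess, and unmasks it by Lewis acid instead of hydrogen; it sets out from 5 and comes back at 19. Isopropyl ethynyl ether F5 is made from propan-2-ol and 7 by the protocol of step 3 and combined with 5 and Et3N as in step 4 to give methyl 4-{[4-oxo-2-(propan-2-yloxy)cyclobut-2-en-1-yl]oxy}benzoate F6. Benzannulation of F6 with 13 as in step 5 should give methyl 4-[4-ethoxy-2-hydroxy-6-(propan-2-yloxy)phenoxy]benzoate F7, and BCl3 in CH2Cl2 at −20 → 0 °C cleaves the isopropyl ether in preference to the ethyl ether and the ester, which gives 19.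

Step 15. Dealkylation at O5 may stay incomplete at temperatures where the 4′-methyl ether is still safe, or benzyl cations may escape the scavenger and alkylate the phloroglucinol rings. The fallback separates the two tasks; it sets out from 31 and comes back at 32. Hydrogenolysis (H2, Pd/C, THF/EtOAc) removes the three benzyl ethers without cations and should give 8-[4-(5,7-dihydroxy-4-oxo-4H-chromen-2-yl)phenoxy]-5-ethoxy-7-hydroxy-2-(4-methoxyphenyl)-4H-chromen-4-one F8. AlCl3 in MeCN at 50 °C then removes only the ethyl ether chelated to the C4 carbonyl and gives 32.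

**Further compounds**
F1 | step 5 | 5-ethoxybenzene-1,3-diol | CCOc1cc(O)cc(O)c1
F2 | step 5 | 1-ethoxy-3,5-bis(methoxymethoxy)benzene | CCOc1cc(OCOC)cc(OCOC)c1
F3 | step 5 | 5-ethoxy-2-iodo-1,3-bis(methoxymethoxy)benzene | CCOc1cc(OCOC)c(I)c(OCOC)c1
F4 | step 5 | methyl 4-[4-ethoxy-2,6-bis(methoxymethoxy)phenoxy]benzoate | CCOc1cc(OCOC)c(Oc2ccc(C(=O)OC)cc2)c(OCOC)c1
F5 | step 4 | isopropyl ethynyl ether | C#COC(C)C
F6 | step 4 | methyl 4-{[4-oxo-2-(propan-2-yloxy)cyclobut-2-en-1-yl]oxy}benzoate (racemic) | O=C1C=C(OC(C)C)C1Oc1ccc(C(=O)OC)cc1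
F7 | step 4 | methyl 4-[4-ethoxy-2-hydroxy-6-(propan-2-yloxy)phenoxy]benzoate | CCOc1cc(O)c(Oc2ccc(C(=O)OC)cc2)c(OC(C)C)c1
F8 | step 15 | 8-[4-(5,7-dihydroxy-4-oxo-4H-chromen-2-yl)phenoxy]-5-ethoxy-7-hydroxy-2-(4-methoxyphenyl)-4H-chromen-4-one | CCOc1cc(O)c(Oc2ccc(-c3cc(=O)c4c(O)cc(O)cc4o3)cc2)c2oc(-c3ccc(OC)cc3)cc(=O)c12
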